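**Remark (assumption):** The SMILES is read as the (2S)-flavanone (CIP order at C2: O1 > C1' > C3 > H). "Prenyl" means 3-methylbut-2-en-1-yl, "reverse prenyl" means 2-methylbut-3-en-2-yl, and MOM means methoxymethyl. 5,7-Dihydroxychromone (1) and 4-bromoresorcinol (8) are taken as purchasable.

**Numbering used throughout:** 1 5,7-dihydroxychromone; 2 its 7-O-MOM ether; 3 the 5-O-prenyl ether of 2; 4 and 5 dienone intermediates; 6 5-hydroxy-7-MOMO-8-prenylchromone; 7 5,7-bis(MOMO)-8-prenylchromone; 8 4-bromoresorcinol; 9 its mono-prenyl ether; 10 the MOM ether of 9; 11 dienone intermediate; 12 the Claisen phenol; 13 the bis-MOM aryl bromide; 14 aryllithium; 15 borate; 16 arylboronic acid; 17 tetra-MOM (2S)-flavanone; 18 target.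

## Analysis of the target

The target is a flavanone. Ring A (C4a, C5–C8, C8a) is a phloroglucinol-type benzene with free OH at C5 and C7 and a prenyl group at C8. Ring C is the dihydropyranone (O1, C2, C3, C4). Ring B (C1'–C6') is a resorcinol with OH at C2' and C4' and a reverse prenyl group at C5'.

C2 is the only stereocentre; it carries O1, C3, H and C1' and is S. This centre is labile: base opens ring C by E1cB through the C3 enolate, and acid can ionise the C2–O1 bond because a cation at C2 is stabilised by O2' and O4'. Both paths racemise.

The two C5 units are separate regiochemical problems. On ring A the prenyl group must sit at C8 (next to C8a and O1) and not at the electronically equivalent C6. On ring B the chain must be bound through its tertiary carbon at C5', ortho to O4'.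

The sensitive groups are four phenols (O5–H chelated to the C4 carbonyl), a trisubstituted alkene ortho to O7–H and a vinyl group ortho to O4'–H. Both alkenes can cyclise onto the neighbouring phenol under strong acid, and they exclude hydrogenation and electrophilic oxidants late in the route.

The feature the route exploits is that C2 is the β-carbon of the C4 ketone inside ring C, and its only bond to ring B is C2–C1'. Cutting this bond leaves an achiral, aromatic chromone (rings A and C with a C2=C3 double bond) and an aryl nucleophile (ring B). One catalyst-controlled conjugate arylation can then join the halves and set C2 without ring C ever being opened or closed.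

Two further relations serve the side chains. C8 is para to O5, which is peri to the C4 carbonyl, and C5' is ortho to O4'. Both C–C bonds can therefore be traced back to O-prenyl ethers through [3,3] shifts.

## Retrosynthetic reasoning

**18 ⇒ 17.** The four O–H bonds are traced back to four MOM ethers. One group type is used for all phenols because it survives carbonate, hydride, organolithium, the rhodium step and 190 °C, and leaves under mild acid. The last step forms no C–C bond and should not touch C2.

**17 ⇒ 7 + 16 (key disconnection, C2–C1').** The cut is made here because it divides the molecule into two halves of similar size, each carrying one C5 unit already in place. It also puts the creation of the labile stereocentre at the penultimate step. Ring C arrives closed in 7, so neither a reversible oxa-Michael closure nor a choice between the two ortho oxygens of ring A can arise. The forward reaction must add the aryl group of 16 to C2 of 7 on one enantioface, tolerate an ortho-alkoxy, electron-rich aryl donor and two isolated alkenes, and leave the product ring closed.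

**7 ⇒ 6 ⇒ 3 (C8–CH2 bond of the prenyl group).** The chelated phenol 6 is capped to give 7. Chain 6 is traced back by a retro para-Claisen–Cope sequence to the O5-prenyl ether 3. O5 is chosen because it is peri to the C4 carbonyl, so a Lewis acid can chelate and activate exactly this ether. The position para to O5 is C8, and two successive allyl inversions return the linear chain. Since O1 is already fixed at C8a in the chromone, C6 versus C8 is decided by the sigmatropic path and not by a protecting-group pattern.

**3 ⇒ 2 ⇒ 1.** Two O-alkylations are distinguished by the hydrogen bond of O5–H to the carbonyl: O7 reacts first and O5 second.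

**16 ⇒ 13 (C1'–B from C1'–Br), then 13 ⇒ 12 ⇒ 10 (C5'–C bond of the reverse prenyl group).** The boronic acid comes from the bromide by halogen–lithium exchange. The tertiary attachment at C5' ortho to O4' is the signature of an aromatic Claisen shift of the O4'-prenyl ether 10; the single allyl inversion gives the branched chain. In 10 the bromine at C1' forces the neighbouring OMOM group to lie over the position between the two oxygens. This should steer the shift to C5', and the bromine also blocks the para position.

**10 ⇒ 9 ⇒ 8.** The two oxygens of 8 are distinguished as a bis-phenoxide: the oxygen para to bromine is more basic and unhindered and takes the prenyl group; the other then takes the MOM group.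

## Alternatives that were turned down

**Alternative 1:** The textbook disconnection cuts C2–C3 and O1–C2. The forward key step is a Claisen–Schmidt condensation of the ring A methyl ketone A2 with the ring B aldehyde A3 to give the 2'-hydroxychalcone A1, followed by 6-endo oxa-Michael closure. It was turned down for three reasons.
- The oxa-Michael step is reversible and under thermodynamic control, so it gives the racemate and would erode any induced excess. Enantioselective closures of chalcones such as A1 that lack an activating ester at C3 are not dependable, and adding and removing such an ester costs about three steps.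
- A2 needs the oxygen next to the prenyl group free and the other ortho oxygen protected. Differentiating the two ortho oxygens of a phloroglucinol ketone and placing the chain costs about five steps, and an error there puts the prenyl group at C6 instead of C8.
- The total count exceeds that of the chosen route.

**Alternative 2:** Both side-chain C–C bonds (at C8 and at C5') are cut in one operation, leading to the (2S)-bis(O-prenyl) ether A4. The forward key step heats A4 with a europium catalyst so that the O5 ether undergoes a para-Claisen–Cope shift and the O4' ether an ortho-Claisen shift in one flask. It was turned down for these reasons.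
- Only the O5 ether is activated by chelation; the O4' ether needs about 180–190 °C in an amine solvent.
- At that temperature the C2 centre, already present in A4, would be lost by ring opening through the C3 enolate or by ionisation.
- In A4 the OMOM group at C2' has no ortho substituent that pushes it over C3', so regiocontrol on ring B would be weaker than in 10.
- Moving the stereocentre-forming step behind the double shift would require a less established asymmetric reaction on a fully decorated substrate.

The two shifts were therefore kept, but separated and placed before the stereocentre.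

**Alternative 3:** Only O1–C2 is cut, with inversion. The forward key step is an enantioselective aldol or ketone reduction to the (3R)-β-hydroxy ketone A5, followed by Mitsunobu ring closure by the ortho phenol. It was turned down for these reasons.
- The activated oxyphosphonium intermediate sits on a benzylic carbon bearing a 2,4-dialkoxyaryl group. It should ionise, and SN1 closure and E1 elimination to A1 would compete with clean inversion.
- A5 is also prone to retro-aldol cleavage and dehydration.
- The route still needs A2 and A3 and adds two or three steps to Alternative 1.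

Key step: step 10

## Route

Step 1
Reactants: 1 5,7-dihydroxy-4H-chromen-4-one
Product: 2 5-hydroxy-7-(methoxymethoxy)-4H-chromen-4-one
Conditions: MOMCl (1.1 equiv), iPr2NEt (1.5 equiv), CH2Cl2, 0 °C to rt
Reagents that add atoms: chloromethyl methyl ether, COCCl
Why: O-alkylation (MOM protection): O5–H is locked in a hydrogen bond to the C4 carbonyl and is far less acidic and nucleophilic than the vinylogous-acid O7–H, so one equivalent of reagent with an amine base should protect O7 only.

Step 2
Reactants: 2 5-hydroxy-7-(methoxymethoxy)-4H-chromen-4-one
Product: 3 7-(methoxymethoxy)-5-[(3-methylbut-2-en-1-yl)oxy]-4H-chromen-4-one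
Conditions: prenyl bromide (1.5 equiv), K2CO3 (3 equiv), DMF, 50 °C
Reagents that add atoms: 1-bromo-3-methylbut-2-ene (prenyl bromide), CC(C)=CCBr
Why: Williamson ether synthesis on the chelated phenol: carbonate in DMF breaks the hydrogen bond, O5 is the only nucleophilic oxygen left, and SN2 at the primary allylic bromide gives the linear O-prenyl ether; the chromone and the MOM acetal are stable to K2CO3.

Step 3
Reactants: 3 7-(methoxymethoxy)-5-[(3-methylbut-2-en-1-yl)oxy]-4H-chromen-4-one
Product: 6 5-hydroxy-7-(methoxymethoxy)-8-(3-methylbut-2-en-1-yl)-4H-chromen-4-one, via ortho-dienone 4 (not isolated), via para-dienone 5 (not isolated)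
Conditions: Eu(fod)3 (10 mol%; fod = 6,6,7,7,8,8,8-heptafluoro-2,2-dimethyloctane-3,5-dionate), CHCl3 (ethanol-free), 70 °C, sealed tube
Reagents that add atoms: none
Why: Lewis-acid-catalysed para-Claisen–Cope rearrangement of a peri-carbonyl aryl prenyl ether: the trivalent europium centre chelates C4=O and O5 and accelerates the aromatic Claisen [3,3] shift to C6 (dienone 4); a Cope [3,3] shift then carries the chain from the crowded C6 to C8 (dienone 5) before tautomerisation to the chelated phenol. Two allyl inversions return the linear prenyl group, and because C8a already bears O1 the position para to O5 can only be C8.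

Step 4
Reactants: 6 5-hydroxy-7-(methoxymethoxy)-8-(3-methylbut-2-en-1-yl)-4H-chromen-4-one
Product: 7 5,7-bis(methoxymethoxy)-8-(3-methylbut-2-en-1-yl)-4H-chromen-4-one
Conditions: NaH (1.3 equiv), MOMCl (1.3 equiv), DMF, 0 °C to rt
Reagents that add atoms: chloromethyl methyl ether, COCCl
Why: O-alkylation (MOM protection) of the chelated phenol after full deprotonation with NaH; capping O5 removes the acetylacetonate-like O5/O4 chelating site that could otherwise bind rhodium in step 10.

Step 5
Reactants: 8 4-bromobenzene-1,3-diol (4-bromoresorcinol)
Product: 9 2-bromo-5-[(3-methylbut-2-en-1-yl)oxy]phenol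
Conditions: NaH (2.1 equiv), DMF, 0 °C; prenyl bromide (1.0 equiv), 0 °C; aq HCl (1 M) quench
Reagents that add atoms: 1-bromo-3-methylbut-2-ene (prenyl bromide), CC(C)=CCBr
Why: Regioselective Williamson alkylation of a bis-phenoxide: with both oxygens deprotonated, the phenoxide para to bromine is the more basic and less hindered one and should take up the single equivalent of allylic bromide; the ortho-bromophenoxide is inductively stabilised and shielded. The two possible monoethers differ strongly in polarity (one has an OH ortho to bromine), so the wanted one can be purified at this stage.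

Step 6
Reactants: 9 2-bromo-5-[(3-methylbut-2-en-1-yl)oxy]phenol
Product: 10 1-bromo-2-(methoxymethoxy)-4-[(3-methylbut-2-en-1-yl)oxy]benzene
Conditions: MOMCl (1.3 equiv), iPr2NEt (2 equiv), CH2Cl2, 0 °C to rt
Reagents that add atoms: chloromethyl methyl ether, COCCl
Why: MOM protection (O-alkylation) of the remaining ortho-bromophenol; the group serves as a steric marker in step 7, as a lithium-stable ether in step 9 and as a small ortho substituent in step 10.

Step 7
Reactants: 10 1-bromo-2-(methoxymethoxy)-4-[(3-methylbut-2-en-1-yl)oxy]benzene
Product: 12 4-bromo-5-(methoxymethoxy)-2-(2-methylbut-3-en-2-yl)phenol, via cyclohexadienone 11 (not isolated)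
Conditions: N,N-diethylaniline (degassed), 190 °C, argon, 2–4 h
Reagents that add atoms: none
Why: Thermal aromatic Claisen rearrangement: the [3,3] shift gives dienone 11, which tautomerises to the phenol, and the allyl inversion attaches the chain through its tertiary carbon as the 2-methylbut-3-en-2-yl group. Of the two ortho positions of 10, C3 lies between two oxygens and is covered by the OCH2OCH3 group, which the adjacent bromine forces to point toward C3, so migration should go to C5. The para position is blocked by bromine, so no Cope step can follow.

Step 8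
Reactants: 12 4-bromo-5-(methoxymethoxy)-2-(2-methylbut-3-en-2-yl)phenol
Product: 13 1-bromo-2,4-bis(methoxymethoxy)-5-(2-methylbut-3-en-2-yl)benzene
Conditions: NaH (1.3 equiv), MOMCl (1.3 equiv), THF/DMF, 0 °C to rt
Reagents that add atoms: chloromethyl methyl ether, COCCl
Why: MOM protection (O-alkylation) of the hindered phenol via its sodium salt; both oxygens of ring B then carry the same acid-labile, organolithium-stable group.

Step 9
Reactants: 13 1-bromo-2,4-bis(methoxymethoxy)-5-(2-methylbut-3-en-2-yl)benzene
Product: 16 [2,4-bis(methoxymethoxy)-5-(2-methylbut-3-en-2-yl)phenyl]boronic acid, via aryllithium 14 (not isolated), via lithium triisopropoxyborate 15 (not isolated)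
Conditions: n-BuLi (1.05 equiv), THF, −78 °C; B(OiPr)3 (1.5 equiv), −78 °C to rt; H2O, neutral work-up
Reagents that add atoms: triisopropyl borate, CC(C)OB(OC(C)C)OC(C)C; water, O
Why: Bromine–lithium exchange followed by borylation with a trialkyl borate and hydrolysis: exchange at −78 °C is much faster than ortho-lithiation between the two OMOM groups, and aryllithium 14 is stabilised by chelation to the neighbouring OMOM oxygen. Neutral hydrolysis of the ate complex 15 avoids protodeboronation of the electron-rich boronic acid.

Step 10
Reactants: 7 5,7-bis(methoxymethoxy)-8-(3-methylbut-2-en-1-yl)-4H-chromen-4-one; 16 [2,4-bis(methoxymethoxy)-5-(2-methylbut-3-en-2-yl)phenyl]boronic acid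
Product: 17 (2S)-2-[2,4-bis(methoxymethoxy)-5-(2-methylbut-3-en-2-yl)phenyl]-5,7-bis(methoxymethoxy)-8-(3-methylbut-2-en-1-yl)-2,3-dihydro-4H-chromen-4-one
Conditions: 16 (2.0 equiv), [RhCl(C2H4)2]2 (2.5 mol%), (S,S)-Ph-bod* [(1S,4S)-2,5-diphenylbicyclo[2.2.2]octa-2,5-diene, 5.5 mol%], KOH (10 mol%), 1,4-dioxane/H2O 10:1, 40 °C
Reagents that add atoms: none
Why: Hayashi–Miyaura-type asymmetric 1,4-addition, a reaction type established for chromones as a route to flavanones: the hydroxorhodium–diene complex undergoes transmetalation with 16, the aryl-rhodium species binds the C2=C3 bond of 7, migratory insertion places the aryl group on C2 and gives an oxa-π-allyl rhodium enolate, and water protonates it to release 17 and return the hydroxorhodium complex. No ring is closed in this step; ring C is brought in intact from 7, so no mode of ring closure has to be controlled and the ring-opened manifold is never entered. The new stereocentre C2 is set by the catalyst alone, since neither partner is chiral: the C2-symmetric diene on monovalent rhodium leaves one enantioface of the enone open, and delivery of the aryl group to the Re face of C2 (O1 > C3 > H) gives 2S. The (S,S) ligand is proposed by analogy with the sense of induction of this ligand family with cyclic enones, and the (R,R) ligand is the immediate remedy if the opposite sense is found. The step needs 1,4- rather than 1,2-addition, which is inherent in the insertion mechanism, and chemoselectivity for the enone over the prenyl and vinyl groups, which as unactivated alkenes do not insert into aryl–rhodium bonds under these conditions. Transmetalation must outrun protodeboronation of the electron-rich, ortho-substituted boronic acid; two equivalents of 16, a diene ligand (the most active class for aryl transfer), 40 °C and a minimum of base serve this, and the ortho OMOM group is small and able to pre-coordinate. Protonation of the rhodium enolate must outrun β-elimination of the O1 phenoxide, which the water-containing medium secures, and the O5 MOM ether prevents an O5/O4 chelate from sequestering rhodium. Because only about 0.1 equivalent of hydroxide is present, base-induced ring opening of 17, and with it loss of configuration, should be negligible.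

Step 11
Reactants: 17 (2S)-2-[2,4-bis(methoxymethoxy)-5-(2-methylbut-3-en-2-yl)phenyl]-5,7-bis(methoxymethoxy)-8-(3-methylbut-2-en-1-yl)-2,3-dihydro-4H-chromen-4-one
Product: 18 (2S)-2-[2,4-dihydroxy-5-(2-methylbut-3-en-2-yl)phenyl]-5,7-dihydroxy-8-(3-methylbut-2-en-1-yl)-2,3-dihydro-4H-chromen-4-one (AChE-IN-17)
Conditions: HCl (1.25 M in MeOH), THF, 0 °C to rt, monitored; NaHCO3 quench
Reagents that add atoms: none
Why: Acid-catalysed acetal exchange (MOM cleavage): protonation of the acetal oxygen and transfer of the methoxymethyl group to methanol frees the four phenols. Dilute anhydrous HCl at or below room temperature is chosen because alkene protonation (needed for cyclisation onto a neighbouring phenol) and ionisation of the C2–O1 bond both require stronger acid or heat, so the side chains and the C2 configuration should survive.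

## Compound list

1 | 5,7-dihydroxy-4H-chromen-4-one | O=c1ccoc2cc(O)cc(O)c12 | starting material
2 | 5-hydroxy-7-(methoxymethoxy)-4H-chromen-4-one | O=c1ccoc2cc(OCOC)cc(O)c12 | intermediate
3 | 7-(methoxymethoxy)-5-[(3-methylbut-2-en-1-yl)oxy]-4H-chromen-4-one | O=c1ccoc2cc(OCOC)cc(OCC=C(C)C)c12 | intermediate
4 | rac-7-(methoxymethoxy)-6-(2-methylbut-3-en-2-yl)-4H-chromene-4,5(6H)-dione (ortho-dienone, formed in the flask, not isolated) | O=C1C(C(C)(C)C=C)C(OCOC)=CC2=C1C(=O)C=CO2 | intermediate
5 | rac-7-(methoxymethoxy)-8-(3-methylbut-2-en-1-yl)-4H-chromene-4,5(8H)-dione (para-dienone, formed in the flask, not isolated) | O=C1C=C(OCOC)C(CC=C(C)C)C2=C1C(=O)C=CO2 | intermediate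
6 | 5-hydroxy-7-(methoxymethoxy)-8-(3-methylbut-2-en-1-yl)-4H-chromen-4-one | O=c1ccoc2c(CC=C(C)C)c(OCOC)cc(O)c12 | intermediate
7 | 5,7-bis(methoxymethoxy)-8-(3-methylbut-2-en-1-yl)-4H-chromen-4-one | O=c1ccoc2c(CC=C(C)C)c(OCOC)cc(OCOC)c12 | intermediate
8 | 4-bromobenzene-1,3-diol | Oc1ccc(Br)c(O)c1 | starting material
9 | 2-bromo-5-[(3-methylbut-2-en-1-yl)oxy]phenol | Oc1cc(OCC=C(C)C)ccc1Br | intermediate
10 | 1-bromo-2-(methoxymethoxy)-4-[(3-methylbut-2-en-1-yl)oxy]benzene | COCOc1cc(OCC=C(C)C)ccc1Br | intermediate
11 | rac-4-bromo-3-(methoxymethoxy)-6-(2-methylbut-3-en-2-yl)cyclohexa-2,4-dien-1-one (formed in the flask, not isolated) | O=C1C=C(OCOC)C(Br)=CC1C(C)(C)C=C | intermediate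
12 | 4-bromo-5-(methoxymethoxy)-2-(2-methylbut-3-en-2-yl)phenol | Oc1cc(OCOC)c(Br)cc1C(C)(C)C=C | intermediate
13 | 1-bromo-2,4-bis(methoxymethoxy)-5-(2-methylbut-3-en-2-yl)benzene | COCOc1cc(OCOC)c(Br)cc1C(C)(C)C=C | intermediate
14 | [2,4-bis(methoxymethoxy)-5-(2-methylbut-3-en-2-yl)phenyl]lithium (formed in the flask, not isolated) | [Li]c1cc(C(C)(C)C=C)c(OCOC)cc1OCOC | intermediate
15 | lithium [2,4-bis(methoxymethoxy)-5-(2-methylbut-3-en-2-yl)phenyl]tri(propan-2-yloxy)borate (formed in the flask, not isolated) | [Li+].CC(C)O[B-](OC(C)C)(OC(C)C)c1cc(C(C)(C)C=C)c(OCOC)cc1OCOC | intermediate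
16 | [2,4-bis(methoxymethoxy)-5-(2-methylbut-3-en-2-yl)phenyl]boronic acid | OB(O)c1cc(C(C)(C)C=C)c(OCOC)cc1OCOC | intermediate
17 | (2S)-2-[2,4-bis(methoxymethoxy)-5-(2-methylbut-3-en-2-yl)phenyl]-5,7-bis(methoxymethoxy)-8-(3-methylbut-2-en-1-yl)-2,3-dihydro-4H-chromen-4-one | C=CC(C)(C)c1cc([C@@H]2CC(=O)c3c(OCOC)cc(OCOC)c(CC=C(C)C)c3O2)c(OCOC)cc1OCOC | intermediate
18 | (2S)-2-[2,4-dihydroxy-5-(2-methylbut-3-en-2-yl)phenyl]-5,7-dihydroxy-8-(3-methylbut-2-en-1-yl)-2,3-dihydro-4H-chromen-4-one | C=CC(C)(C)c1cc([C@@H]2CC(=O)c3c(O)cc(O)c(CC=C(C)C)c3O2)c(O)cc1O | target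

## Step count and least certain steps

Total step count: 11. Longest linear sequence: 7 steps (steps 5–11, from 8 to 18); the ring A/C branch (steps 1–4) joins at step 10.

**Step 10 (key step).** The most likely failure is slow aryl transfer. The chromone is an electron-rich, weakly electrophilic acceptor, and the boronic acid is ortho-substituted and prone to protodeboronation, so the donor may be consumed before insertion occurs. A second risk is incomplete facial control with an ortho-substituted aryl group.

The fallback changes the bond that is formed:
- From 7, aqueous NaOH in ethanol at reflux should open the pyranone ring and cleave the resulting formyl ketone to the methyl ketone 1-[2-hydroxy-4,6-bis(methoxymethoxy)-3-(3-methylbut-2-en-1-yl)phenyl]ethan-1-one F1.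
- From 13, the aryllithium 14 is quenched with DMF to give 2,4-bis(methoxymethoxy)-5-(2-methylbut-3-en-2-yl)benzaldehyde F2.
- Claisen–Schmidt condensation (KOH, EtOH) should give (2E)-3-[2,4-bis(methoxymethoxy)-5-(2-methylbut-3-en-2-yl)phenyl]-1-[2-hydroxy-4,6-bis(methoxymethoxy)-3-(3-methylbut-2-en-1-yl)phenyl]prop-2-en-1-one F3.
- NaOAc in refluxing ethanol should close F3 to racemic 2-[2,4-bis(methoxymethoxy)-5-(2-methylbut-3-en-2-yl)phenyl]-5,7-bis(methoxymethoxy)-8-(3-methylbut-2-en-1-yl)-2,3-dihydro-4H-chromen-4-one F4.
- Kinetic resolution of F4 by asymmetric transfer hydrogenation (RhCl[(R,R)-TsDPEN](C5Me5) or its enantiomer, whichever reduces the 2R ketone faster, HCO2H/Et3N) should convert the 2R enantiomer into (2R,4R)-2-[2,4-bis(methoxymethoxy)-5-(2-methylbut-3-en-2-yl)phenyl]-5,7-bis(methoxymethoxy)-8-(3-methylbut-2-en-1-yl)-3,4-dihydro-2H-chromen-4-ol F5 and leave the 2S ketone, which is 17. The route is rejoined there, at the cost of half the material.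

**Step 3.** The sequence may stop after the first [3,3] shift: tautomerisation of the ortho-dienone can compete with the Cope shift and leave the branched chain at C6. The MOM acetal may also be slowly cleaved by the Lewis acid.

The fallback replaces the sigmatropic relay by cross-coupling. From 2, NaH/MOMCl should give 5,7-bis(methoxymethoxy)-4H-chromen-4-one F6. Electrophilic iodination (N-iodosuccinimide, DMF), which in fully O-alkylated 5,7-dioxygenated chromones goes to the less hindered C8, should give 8-iodo-5,7-bis(methoxymethoxy)-4H-chromen-4-one F7. A Stille coupling with tributyl(3-methylbut-2-en-1-yl)stannane and Pd(PPh3)4 in DMF should then install the linear prenyl group and return to the route at 7.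

**Step 5.** Alkylation at the wrong oxygen, double alkylation and C-alkylation of the resorcinolate are the risks; selectivity rests on the basicity and steric difference of the two phenoxides only.

The fallback uses steric differentiation. From 8, chlorotri(propan-2-yl)silane and imidazole should silylate only the unhindered oxygen and give 2-bromo-5-{[tri(propan-2-yl)silyl]oxy}phenol F8. MOM protection gives [4-bromo-3-(methoxymethoxy)phenoxy]tri(propan-2-yl)silane F9. Tetrabutylammonium fluoride frees 4-bromo-3-(methoxymethoxy)phenol F10. Prenyl bromide and K2CO3 then give 10, where the route is rejoined.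

**Step 7.** Migration to the position between the two oxygens may compete. At 190 °C the ortho-(reverse prenyl)phenol can also cyclise onto its own alkene or lose the C5 unit.

The fallback avoids the rearrangement. From 8, double MOM protection should give 1-bromo-2,4-bis(methoxymethoxy)benzene F11. Bromination with N-bromosuccinimide at the position para to one and ortho to the other oxygen gives the symmetrical 1,5-dibromo-2,4-bis(methoxymethoxy)benzene F12. A branched-selective Suzuki–Miyaura mono-coupling with 4,4,5,5-tetramethyl-2-(3-methylbut-2-en-1-yl)-1,3,2-dioxaborolane (Pd(OAc)2, a bulky dialkylbiarylphosphine chosen for attack through the tertiary terminus, K3PO4, with the dibromide in excess) gives 13, where the route is rejoined.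

**Step 11.** Acid may promote cyclisation of a side-chain alkene onto the neighbouring phenol, or ionisation at C2 with loss of configuration, before the last MOM group has left; the O7 and O2'/O4' acetals are slower to cleave than the O5 acetal.

The fallback avoids protic acid. From 17, trimethylsilyl triflate with 2,2'-bipyridyl in CH2Cl2 at 0 °C should exchange the aryl MOM ethers for silyl ethers and give (2S)-8-(3-methylbut-2-en-1-yl)-2-[5-(2-methylbut-3-en-2-yl)-2,4-bis(trimethylsilyloxy)phenyl]-5,7-bis(trimethylsilyloxy)-2,3-dihydro-4H-chromen-4-one F13. Neutral hydrolysis with water then gives 18.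

## Further compounds

F1 | step 10 | 1-[2-hydroxy-4,6-bis(methoxymethoxy)-3-(3-methylbut-2-en-1-yl)phenyl]ethan-1-one | CC(=O)c1c(O)c(CC=C(C)C)c(OCOC)cc1OCOC
F2 | step 10 | 2,4-bis(methoxymethoxy)-5-(2-methylbut-3-en-2-yl)benzaldehyde | O=Cc1cc(C(C)(C)C=C)c(OCOC)cc1OCOC
F3 | step 10 | (2E)-3-[2,4-bis(methoxymethoxy)-5-(2-methylbut-3-en-2-yl)phenyl]-1-[2-hydroxy-4,6-bis(methoxymethoxy)-3-(3-methylbut-2-en-1-yl)phenyl]prop-2-en-1-one | COCOc1cc(OCOC)c(C(=O)/C=C/c2cc(C(C)(C)C=C)c(OCOC)cc2OCOC)c(O)c1CC=C(C)C
F4 | step 10 | racemic 2-[2,4-bis(methoxymethoxy)-5-(2-methylbut-3-en-2-yl)phenyl]-5,7-bis(methoxymethoxy)-8-(3-methylbut-2-en-1-yl)-2,3-dihydro-4H-chromen-4-one | C=CC(C)(C)c1cc(C2CC(=O)c3c(OCOC)cc(OCOC)c(CC=C(C)C)c3O2)c(OCOC)cc1OCOC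
F5 | step 10 | (2R,4R)-2-[2,4-bis(methoxymethoxy)-5-(2-methylbut-3-en-2-yl)phenyl]-5,7-bis(methoxymethoxy)-8-(3-methylbut-2-en-1-yl)-3,4-dihydro-2H-chromen-4-ol | C=CC(C)(C)c1cc([C@H]2C[C@@H](O)c3c(OCOC)cc(OCOC)c(CC=C(C)C)c3O2)c(OCOC)cc1OCOC
F6 | step 3 | 5,7-bis(methoxymethoxy)-4H-chromen-4-one | O=c1ccoc2cc(OCOC)cc(OCOC)c12
F7 | step 3 | 8-iodo-5,7-bis(methoxymethoxy)-4H-chromen-4-one | O=c1ccoc2c(I)c(OCOC)cc(OCOC)c12
F8 | step 5 | 2-bromo-5-{[tri(propan-2-yl)silyl]oxy}phenol | Oc1cc(O[Si](C(C)C)(C(C)C)C(C)C)ccc1Br
F9 | step 5 | [4-bromo-3-(methoxymethoxy)phenoxy]tri(propan-2-yl)silane | COCOc1cc(O[Si](C(C)C)(C(C)C)C(C)C)ccc1Br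
F10 | step 5 | 4-bromo-3-(methoxymethoxy)phenol | COCOc1cc(O)ccc1Br
F11 | step 7 | 1-bromo-2,4-bis(methoxymethoxy)benzene | COCOc1ccc(Br)c(OCOC)c1
F12 | step 7 | 1,5-dibromo-2,4-bis(methoxymethoxy)benzene | COCOc1cc(OCOC)c(Br)cc1Br
F13 | step 11 | (2S)-8-(3-methylbut-2-en-1-yl)-2-[5-(2-methylbut-3-en-2-yl)-2,4-bis(trimethylsilyloxy)phenyl]-5,7-bis(trimethylsilyloxy)-2,3-dihydro-4H-chromen-4-one | C=CC(C)(C)c1cc([C@@H]2CC(=O)c3c(O[Si](C)(C)C)cc(O[Si](C)(C)C)c(CC=C(C)C)c3O2)c(O[Si](C)(C)C)cc1O[Si](C)(C)C
A1 | alternative 1 | (2E)-3-[2,4-bis(methoxymethoxy)-5-(2-methylbut-3-en-2-yl)phenyl]-1-[2-hydroxy-4,6-bis(methoxymethoxy)-3-(3-methylbut-2-en-1-yl)phenyl]prop-2-en-1-one | COCOc1cc(OCOC)c(C(=O)/C=C/c2cc(C(C)(C)C=C)c(OCOC)cc2OCOC)c(O)c1CC=C(C)C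
A2 | alternative 1 | 1-[2-hydroxy-4,6-bis(methoxymethoxy)-3-(3-methylbut-2-en-1-yl)phenyl]ethan-1-one | CC(=O)c1c(O)c(CC=C(C)C)c(OCOC)cc1OCOC
A3 | alternative 1 | 2,4-bis(methoxymethoxy)-5-(2-methylbut-3-en-2-yl)benzaldehyde | O=Cc1cc(C(C)(C)C=C)c(OCOC)cc1OCOC
A4 | alternative 2 | (2S)-7-(methoxymethoxy)-2-{2-(methoxymethoxy)-4-[(3-methylbut-2-en-1-yl)oxy]phenyl}-5-[(3-methylbut-2-en-1-yl)oxy]-2,3-dihydro-4H-chromen-4-one | COCOc1cc(OCC=C(C)C)ccc1[C@@H]1CC(=O)c2c(OCC=C(C)C)cc(OCOC)cc2O1
A5 | alternative 3 | (3R)-3-[2,4-bis(methoxymethoxy)-5-(2-methylbut-3-en-2-yl)phenyl]-3-hydroxy-1-[2-hydroxy-4,6-bis(methoxymethoxy)-3-(3-methylbut-2-en-1-yl)phenyl]propan-1-one | COCOc1cc(OCOC)c(C(C)(C)C=C)cc1[C@H](O)CC(=O)c1c(O)c(CC=C(C)C)c(OCOC)cc1OCOC
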